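**Retrosynthetic overview**
1. Target 27 is a (2S)-flavanone; the last step only removes three MOM ethers from 25.
2. Ring C is cut at O1–C8a and C4–C4a: aryne 21 (from ortho-silylaryl triflate 11) plus (S)-β-silyloxy Weinreb amide 20, united by O-arylation and acyl capture in one operation.
3. Enabling feature: in ring A the ether oxygen O1 and the acyl carbon C4 sit on adjacent carbons C8a and C4a (the two carbons of an aryne) and are 1,3-related through C2–C3 (a β-oxy carbonyl chain); the C5 oxygen next to C4a decides which aryne carbon takes O and which takes C.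
4. 11 comes from phloroglucinol (bis-MOM ether, carbamate, one-flask double directed ortho-metalation for TMS then prenyl, triflate). 20 comes from 7-hydroxy-2,2-dimethylchroman-4-one (chromene, ortho-formylation, MOM, acetamide aldol, oxidation, asymmetric transfer hydrogenation that sets C2, TMS ether).
5. Ring order: ring A and the chromene (ring B with its pyran) come from the starting materials; ring C is closed last, in step 12.

Key step: step 12

Remark: flavanone numbering is used (O1, C2, C3, C4, C4a, C5–C8, C8a; ring A = benzo ring, ring C = pyranone, ring B = the 2-aryl group with its fused dimethylpyran). The stereocentre in the SMILES is read as (2S). MOM = methoxymethyl, TMS = trimethylsilyl, TBS = tert-butyldimethylsilyl. Phloroglucinol and 7-hydroxy-2,2-dimethylchroman-4-one are taken as commercial.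

Step 1
Reactants: 1 phloroglucinol
Product: 2 3,5-bis(methoxymethoxy)phenol
Conditions: MOMCl (2.0 equiv), iPr2NEt, DMF, 0 °C to rt
Reagents that add atoms: chloromethyl methyl ether, COCCl
Why: Base-mediated O-alkylation of a phenol with an α-chloro ether; the reaction is statistical, so two equivalents are used and the bis-ether is separated from the mono- and tris-ethers (the mono-ether can be put through again).

Step 2
Reactants: 2 3,5-bis(methoxymethoxy)phenol
Product: 3 3,5-bis(methoxymethoxy)phenyl N-isopropylcarbamate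
Conditions: iPrNCO, Et3N (cat.), CH2Cl2, rt
Reagents that add atoms: isopropyl isocyanate, CC(C)N=C=O
Why: Amine-catalysed addition of the phenol to the isocyanate gives an N-monoalkyl carbamate, which is a strong ortho-directing group and can later be expelled as the isocyanate.

Step 3
Reactants: 3 3,5-bis(methoxymethoxy)phenyl N-isopropylcarbamate
Product: 9 3,5-bis(methoxymethoxy)-2-(3-methylbut-2-en-1-yl)-6-(trimethylsilyl)phenyl N-isopropylcarbamate, via N-silyl carbamate 4 (not isolated), via first aryllithium 5 (not isolated), via N-silyl arylsilane 6 (not isolated), via second aryllithium 7 (not isolated), via N-silyl prenylarene 8 (not isolated)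
Conditions: TBSOTf, TMEDA, Et2O, 0 °C to rt; TMEDA, n-BuLi, −78 °C; TMSCl (1.05 equiv), −78 °C to rt; n-BuLi, TMEDA, −78 °C; CuBr·SMe2 (10 mol%), prenyl bromide, −78 to −20 °C; aq. NH4Cl/MeOH work-up
Reagents that add atoms: chlorotrimethylsilane, C[Si](C)(C)Cl; 1-bromo-3-methylbut-2-ene (prenyl bromide), CC(C)=CCBr; tert-butyldimethylsilyl triflate, CC(C)(C)[Si](C)(C)OS(=O)(=O)C(F)(F)F (temporary N-silyl group of 4 to 8 only, lost in the work-up)
Why: Two directed ortho-metalations in one flask on the temporarily N-silylated carbamate: the carbamate (the strongest director present) and a neighbouring MOM ether should send the first lithiation to the carbon between them, where TMSCl traps it, and the second lithiation to the only other carbon flanked by the carbamate, where copper-catalysed SN2 allylation with prenyl bromide follows, the silyl group going on first so that no allylic/benzylic prenyl CH2 is present during a lithiation and the N-silyl group staying on until the work-up.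

Step 4
Reactants: 9 3,5-bis(methoxymethoxy)-2-(3-methylbut-2-en-1-yl)-6-(trimethylsilyl)phenyl N-isopropylcarbamate
Product: 11 3,5-bis(methoxymethoxy)-2-(3-methylbut-2-en-1-yl)-6-(trimethylsilyl)phenyl trifluoromethanesulfonate, via silylphenol 10 (not isolated)
Conditions: Et2NH, DBU, MeCN, 40 °C; then PhNTf2, rt
Reagents that add atoms: N-phenylbis(trifluoromethanesulfonimide), O=S(=O)(N(c1ccccc1)S(=O)(=O)C(F)(F)F)C(F)(F)F
Why: Base-induced E1cB loss of isopropyl isocyanate (trapped by diethylamine as a urea) frees the hindered phenoxide of 10, which is triflated in the same flask by triflyl transfer from PhNTf2 to give the ortho-silylaryl triflate.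

Step 5
Reactants: 12 7-hydroxy-2,2-dimethylchroman-4-one
Product: 14 2,2-dimethyl-2H-chromen-7-ol, via benzylic alcohol 13 (not isolated)
Conditions: NaBH4, MeOH/THF, 0 °C to rt; then p-TsOH·H2O (cat.), THF, 50 °C
Reagents that add atoms: none
Why: Hydride reduction of the aryl ketone gives the benzylic alcohol 13, and acid-catalysed E1 dehydration (cation stabilised by the ring oxygen and the para hydroxyl) gives the chromene.

Step 6
Reactants: 14 2,2-dimethyl-2H-chromen-7-ol
Product: 15 7-hydroxy-2,2-dimethyl-2H-chromene-6-carbaldehyde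
Conditions: MgCl2, Et3N, (CH2O)n, MeCN, reflux; dilute aq. HCl work-up
Reagents that add atoms: paraformaldehyde (as formaldehyde), C=O
Why: Magnesium-mediated ortho-formylation of a phenol (Casnati–Skattebøl): the magnesium phenoxide delivers formaldehyde to an ortho carbon and a second formaldehyde oxidises the benzylic alkoxide; C6 should be preferred over C8, which lies between two oxygens, as with 3-alkoxyphenols.

Step 7
Reactants: 15 7-hydroxy-2,2-dimethyl-2H-chromene-6-carbaldehyde
Product: 16 7-(methoxymethoxy)-2,2-dimethyl-2H-chromene-6-carbaldehyde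
Conditions: MOMCl, iPr2NEt, DMAP (cat.), CH2Cl2, 0 °C to rt
Reagents that add atoms: chloromethyl methyl ether, COCCl
Why: O-alkylation of the chelated phenol; MOM is chosen because it survives enolates, fluoride and transfer hydrogenation and can be removed at the end without hydrogenolysis or strong acid.

Step 8
Reactants: 16 7-(methoxymethoxy)-2,2-dimethyl-2H-chromene-6-carbaldehyde
Product: 17 rac-3-hydroxy-N-methoxy-3-[7-(methoxymethoxy)-2,2-dimethyl-2H-chromen-6-yl]-N-methylpropanamide
Conditions: N-methoxy-N-methylacetamide, LiN(iPr)2 (LDA), THF, −78 °C; then 16, −78 °C; AcOH quench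
Reagents that add atoms: N-methoxy-N-methylacetamide, CC(=O)N(C)OC
Why: Aldol addition of the lithium enolate of the Weinreb acetamide to the aldehyde; the carbinol is made racemic on purpose because the configuration is set after oxidation.

Step 9
Reactants: 17 rac-3-hydroxy-N-methoxy-3-[7-(methoxymethoxy)-2,2-dimethyl-2H-chromen-6-yl]-N-methylpropanamide
Product: 18 N-methoxy-3-[7-(methoxymethoxy)-2,2-dimethyl-2H-chromen-6-yl]-N-methyl-3-oxopropanamide
Conditions: Dess–Martin periodinane, CH2Cl2, 0 °C to rt
Reagents that add atoms: none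
Why: Dess–Martin oxidation of the benzylic secondary alcohol to the β-keto amide, which should leave the chromene alkene and the MOM ether untouched.

Step 10
Reactants: 18 N-methoxy-3-[7-(methoxymethoxy)-2,2-dimethyl-2H-chromen-6-yl]-N-methyl-3-oxopropanamide
Product: 19 (3S)-3-hydroxy-N-methoxy-3-[7-(methoxymethoxy)-2,2-dimethyl-2H-chromen-6-yl]-N-methylpropanamide
Conditions: RuCl(p-cymene)[(S,S)-TsDPEN] (2 mol%), HCO2H/Et3N (5:2), CH2Cl2, 30 °C
Reagents that add atoms: none
Why: Noyori asymmetric transfer hydrogenation of an aryl ketone: with the (S,S)-TsDPEN ligand hydride should be delivered as in acetophenone to (S)-1-phenylethanol (aryl ring against the η6-arene of the catalyst), giving the (3S)-carbinol that becomes C2 of the flavanone, without reducing the chromene C=C.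

Step 11
Reactants: 19 (3S)-3-hydroxy-N-methoxy-3-[7-(methoxymethoxy)-2,2-dimethyl-2H-chromen-6-yl]-N-methylpropanamide
Product: 20 (3S)-N-methoxy-3-[7-(methoxymethoxy)-2,2-dimethyl-2H-chromen-6-yl]-N-methyl-3-(trimethylsilyloxy)propanamide
Conditions: TMSCl, imidazole, CH2Cl2, 0 °C; filtration through basic Al2O3, used directly
Reagents that add atoms: chlorotrimethylsilane, C[Si](C)(C)Cl
Why: Silylation of the secondary alcohol removes the only O–H proton so that the alkoxide can later be released by fluoride; the stereocentre is not touched.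

Step 12
Reactants: 11 3,5-bis(methoxymethoxy)-2-(3-methylbut-2-en-1-yl)-6-(trimethylsilyl)phenyl trifluoromethanesulfonate; 20 (3S)-N-methoxy-3-[7-(methoxymethoxy)-2,2-dimethyl-2H-chromen-6-yl]-N-methyl-3-(trimethylsilyloxy)propanamide
Product: 25 (2S)-5,7-bis(methoxymethoxy)-2-[7-(methoxymethoxy)-2,2-dimethyl-2H-chromen-6-yl]-8-(3-methylbut-2-en-1-yl)chroman-4-one, via aryne 21 (not isolated), via cesium alkoxide 22 (not isolated), via aryl anion 23 (not isolated), via carbinolamine oxide 24 (not isolated)
Conditions: CsF (4 equiv), 18-crown-6, THF, −20 °C to rt, slow addition of 11; then AcOH, −20 °C; H2O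
Reagents that add atoms: cesium fluoride, [Cs+].[F-] (cesium is only the counter-ion of 22 to 24; no reagent atom remains in 25)
Why: Proposed new method: fluoride strips both trimethylsilyl groups, so that the cesium alkoxide 22 and the aryne 21 are set free side by side with no O–H or N–H proton in the flask; 22 adds through oxygen to the aryne carbon that carried the triflate (the future C8a), and the aryl anion 23 formed at the future C4a attacks the Weinreb amide carbonyl to give the carbinolamine oxide 24, which is meant to collapse to the ketone only in the acetic acid quench. The closest known reaction types are the fluoride-mediated annulation of arynes with salicylate esters to xanthones and the insertion of arynes into the N–acyl bond of β-lactams to 2,3-dihydroquinolin-4-ones; the open-chain β-silyloxy amide as four-atom partner is the new element. The O1–C8a bond is formed intermolecularly and ring C is then closed by a 6-exo-trig addition of the aryl anion to the amide C=O. No stereocentre is created: C2 comes from 20 with its C–O bond untouched, and because C4 should stay tetrahedral until the quench the flavanone should not open to the chalcone by β-elimination under the basic conditions. The step needs O-attack at C8a and not at C4a, which the C5 methoxymethoxy group next to C4a should secure (an alkoxy group beside an aryne sends the nucleophile to the remote aryne carbon and the negative charge to the carbon ortho to oxygen), with the prenyl group at C8 as the only steric counterweight. It also needs acylation to outrun protonation or α-deprotonation of 23, which the proton-free silyl ether/fluoride design and the low acidity of amide α-hydrogens are meant to secure.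

Step 13
Reactants: 25 (2S)-5,7-bis(methoxymethoxy)-2-[7-(methoxymethoxy)-2,2-dimethyl-2H-chromen-6-yl]-8-(3-methylbut-2-en-1-yl)chroman-4-one
Product: 27 (2S)-5,7-dihydroxy-2-(7-hydroxy-2,2-dimethyl-2H-chromen-6-yl)-8-(3-methylbut-2-en-1-yl)chroman-4-one, via tris(trimethylsilyl) ether 26 (not isolated)
Conditions: TMSOTf, 2,2′-bipyridyl, MeCN, 0 °C to rt; then H2O, rt
Reagents that add atoms: trimethylsilyl triflate, C[Si](C)(C)OS(=O)(=O)C(F)(F)F (O-silyl groups of 26 only; no reagent atom remains in 27)
Why: Silyl triflate/2,2′-bipyridyl cleavage of aryl MOM ethers: each ArO–CH2OMe is converted into the aryl trimethylsilyl ether under buffered aprotic conditions and water then frees the phenols, so the prenyl group, the chromene and the benzylic C2–O bond are not exposed to strong Brønsted acid or base and C2 is not touched.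

**Compound list**
1 | phloroglucinol (benzene-1,3,5-triol) | Oc1cc(O)cc(O)c1 | starting material
2 | 3,5-bis(methoxymethoxy)phenol | COCOc1cc(O)cc(OCOC)c1 | intermediate
3 | 3,5-bis(methoxymethoxy)phenyl N-isopropylcarbamate | COCOc1cc(OCOC)cc(OC(=O)NC(C)C)c1 | intermediate
4 | 3,5-bis(methoxymethoxy)phenyl N-(tert-butyldimethylsilyl)-N-isopropylcarbamate, formed in the flask | COCOc1cc(OCOC)cc(OC(=O)N(C(C)C)[Si](C)(C)C(C)(C)C)c1 | intermediate
5 | 2-lithio derivative of 4 (lithium between carbamate and MOM ether), formed in the flask | [Li]c1c(OCOC)cc(OCOC)cc1OC(=O)N(C(C)C)[Si](C)(C)C(C)(C)C | intermediate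
6 | 3,5-bis(methoxymethoxy)-2-(trimethylsilyl)phenyl N-(tert-butyldimethylsilyl)-N-isopropylcarbamate, formed in the flask | C[Si](C)(C)c1c(OCOC)cc(OCOC)cc1OC(=O)N(C(C)C)[Si](C)(C)C(C)(C)C | intermediate
7 | 6-lithio derivative of 6 (lithium at the other carbon between carbamate and MOM ether), formed in the flask | [Li]c1c(OCOC)cc(OCOC)c([Si](C)(C)C)c1OC(=O)N(C(C)C)[Si](C)(C)C(C)(C)C | intermediate
8 | 3,5-bis(methoxymethoxy)-2-(3-methylbut-2-en-1-yl)-6-(trimethylsilyl)phenyl N-(tert-butyldimethylsilyl)-N-isopropylcarbamate, formed in the flask | CC(C)=CCc1c(OCOC)cc(OCOC)c([Si](C)(C)C)c1OC(=O)N(C(C)C)[Si](C)(C)C(C)(C)C | intermediate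
9 | 3,5-bis(methoxymethoxy)-2-(3-methylbut-2-en-1-yl)-6-(trimethylsilyl)phenyl N-isopropylcarbamate | CC(C)=CCc1c(OCOC)cc(OCOC)c([Si](C)(C)C)c1OC(=O)NC(C)C | intermediate
10 | 3,5-bis(methoxymethoxy)-2-(3-methylbut-2-en-1-yl)-6-(trimethylsilyl)phenol, formed in the flask | CC(C)=CCc1c(OCOC)cc(OCOC)c([Si](C)(C)C)c1O | intermediate
11 | 3,5-bis(methoxymethoxy)-2-(3-methylbut-2-en-1-yl)-6-(trimethylsilyl)phenyl trifluoromethanesulfonate | CC(C)=CCc1c(OCOC)cc(OCOC)c([Si](C)(C)C)c1OS(=O)(=O)C(F)(F)F | intermediate
12 | 7-hydroxy-2,2-dimethylchroman-4-one | CC1(C)CC(=O)c2ccc(O)cc2O1 | starting material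
13 | 2,2-dimethylchromane-4,7-diol (racemic), formed in the flask | CC1(C)CC(O)c2ccc(O)cc2O1 | intermediate
14 | 2,2-dimethyl-2H-chromen-7-ol | CC1(C)C=Cc2ccc(O)cc2O1 | intermediate
15 | 7-hydroxy-2,2-dimethyl-2H-chromene-6-carbaldehyde | CC1(C)C=Cc2cc(C=O)c(O)cc2O1 | intermediate
16 | 7-(methoxymethoxy)-2,2-dimethyl-2H-chromene-6-carbaldehyde | COCOc1cc2OC(C)(C)C=Cc2cc1C=O | intermediate
17 | rac-3-hydroxy-N-methoxy-3-[7-(methoxymethoxy)-2,2-dimethyl-2H-chromen-6-yl]-N-methylpropanamide | COCOc1cc2OC(C)(C)C=Cc2cc1C(O)CC(=O)N(C)OC | intermediate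
18 | N-methoxy-3-[7-(methoxymethoxy)-2,2-dimethyl-2H-chromen-6-yl]-N-methyl-3-oxopropanamide | COCOc1cc2OC(C)(C)C=Cc2cc1C(=O)CC(=O)N(C)OC | intermediate
19 | (3S)-3-hydroxy-N-methoxy-3-[7-(methoxymethoxy)-2,2-dimethyl-2H-chromen-6-yl]-N-methylpropanamide | COCOc1cc2OC(C)(C)C=Cc2cc1[C@@H](O)CC(=O)N(C)OC | intermediate
20 | (3S)-N-methoxy-3-[7-(methoxymethoxy)-2,2-dimethyl-2H-chromen-6-yl]-N-methyl-3-(trimethylsilyloxy)propanamide | COCOc1cc2OC(C)(C)C=Cc2cc1[C@@H](O[Si](C)(C)C)CC(=O)N(C)OC | intermediate
21 | 3,5-bis(methoxymethoxy)-6-(3-methylbut-2-en-1-yl)benzyne (1,2-didehydrobenzene), formed in the flask | CC(C)=CCC1=C(OCOC)C=C(OCOC)C#C1 | intermediate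
22 | cesium (S)-alkoxide of 19, formed in the flask | COCOc1cc2OC(C)(C)C=Cc2cc1[C@@H]([O-])CC(=O)N(C)OC.[Cs+] | intermediate
23 | cesium aryl anion: (3S)-3-aryloxy amide metalated ortho to the ether oxygen (at the future C4a), formed in the flask | COCOc1cc2OC(C)(C)C=Cc2cc1[C@@H](Oc1[c-]c(OCOC)cc(OCOC)c1CC=C(C)C)CC(=O)N(C)OC.[Cs+] | intermediate
24 | cesium (2S)-4-[methoxy(methyl)amino]-5,7-bis(methoxymethoxy)-2-[7-(methoxymethoxy)-2,2-dimethyl-2H-chromen-6-yl]-8-(3-methylbut-2-en-1-yl)chroman-4-olate (C4 epimers), formed in the flask | CC(C)=CCc1c(OCOC)cc(OCOC)c2c1O[C@H](c1cc3C=CC(C)(C)Oc3cc1OCOC)CC2([O-])N(C)OC.[Cs+] | intermediate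
25 | (2S)-5,7-bis(methoxymethoxy)-2-[7-(methoxymethoxy)-2,2-dimethyl-2H-chromen-6-yl]-8-(3-methylbut-2-en-1-yl)chroman-4-one | CC(C)=CCc1c(OCOC)cc(OCOC)c2c1O[C@H](c1cc3C=CC(C)(C)Oc3cc1OCOC)CC2=O | intermediate
26 | (2S)-8-(3-methylbut-2-en-1-yl)-5,7-bis(trimethylsilyloxy)-2-[2,2-dimethyl-7-(trimethylsilyloxy)-2H-chromen-6-yl]chroman-4-one, formed in the flask | CC(C)=CCc1c(O[Si](C)(C)C)cc(O[Si](C)(C)C)c2c1O[C@H](c1cc3C=CC(C)(C)Oc3cc1O[Si](C)(C)C)CC2=O | intermediate
27 | (2S)-5,7-dihydroxy-2-(7-hydroxy-2,2-dimethyl-2H-chromen-6-yl)-8-(3-methylbut-2-en-1-yl)chroman-4-one (CNP0150213.1) | CC(C)=CCc1c(O)cc(O)c2c1O[C@H](c1cc3c(cc1O)OC(C)(C)C=C3)CC2=O | target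

**Step count**
Total: 13 steps. Longest linear sequence: 9 steps (steps 5 to 13); the other branch is steps 1 to 4.

**Steps most likely to fail, with fallbacks**

Step 12 (key step, proposed new method). What may go wrong: protonation of the aryl anion or α-deprotonation of the amide before ring closure, attack of the alkoxide at the wrong aryne carbon, or decay of the free alkoxide (retro-aldol or elimination) before the aryne is formed. The fallback uses known chemistry (aryne insertion into the C–O bond of a carboxylic acid, oxa-Michael closure, kinetic resolution) and sets out from 16 and 11. Knoevenagel–Doebner condensation of 16 with malonic acid (pyridine, piperidine cat., 90 °C) should give (E)-3-[7-(methoxymethoxy)-2,2-dimethyl-2H-chromen-6-yl]prop-2-enoic acid F1. Heating F1 with 11 and CsF in THF (sealed tube) should O-arylate the carboxylate at C8a and transfer the acyl group to C4a, the same two bonds with the same aryne regiochemistry, to give (E)-1-[2-hydroxy-4,6-bis(methoxymethoxy)-3-(3-methylbut-2-en-1-yl)phenyl]-3-[7-(methoxymethoxy)-2,2-dimethyl-2H-chromen-6-yl]prop-2-en-1-one F2. F2 should close under the basic conditions (or with NaOAc in EtOH) by oxa-Michael addition to racemic 5,7-bis(methoxymethoxy)-2-[7-(methoxymethoxy)-2,2-dimethyl-2H-chromen-6-yl]-8-(3-methylbut-2-en-1-yl)chroman-4-one F3. Kinetic resolution of F3 by asymmetric transfer hydrogenation with RuCl(p-cymene)[(R,R)-TsDPEN] and HCO2H/Et3N should reduce the (2R)-enantiomer to (2R,4R)-5,7-bis(methoxymethoxy)-2-[7-(methoxymethoxy)-2,2-dimethyl-2H-chromen-6-yl]-8-(3-methylbut-2-en-1-yl)chroman-4-ol F4 and leave the (2S)-ketone. The route is rejoined at 25, with at most half of the material.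

Step 3. What may go wrong: lithiation between the two MOM ethers instead of next to the carbamate, an incomplete second metalation in the salt-laden mixture, migration of the carbamoyl group to carbon on warming (anionic Fries rearrangement), or SN2′ attack on prenyl bromide. The fallback avoids the second metalation and sets out from 3. The sequence is stopped after the TMSCl trap (TBSOTf, TMEDA, Et2O; TMEDA, n-BuLi, −78 °C; TMSCl; aq. NH4Cl/MeOH work-up), which should give 3,5-bis(methoxymethoxy)-2-(trimethylsilyl)phenyl N-isopropylcarbamate F5, purified at this stage. Cleavage of the carbamate (Et2NH, DBU, MeCN, 40 °C) should give 3,5-bis(methoxymethoxy)-2-(trimethylsilyl)phenol F6. Tsuji–Trost O-allylation with tert-butyl 2-methylbut-3-en-2-yl carbonate and Pd(PPh3)4 (zerovalent palladium, THF, 0 °C) should give [2,4-bis(methoxymethoxy)-6-(2-methylbut-3-en-2-yloxy)phenyl]trimethylsilane F7. Aromatic Claisen rearrangement of F7 (toluene, 110 °C) into the only free ortho position should deliver the prenyl group next to the phenol. The route is rejoined at 10, which is triflated with PhNTf2/DBU as in the second half of step 4 to give 11.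

Step 10. What may go wrong: slow or poorly face-selective hydride transfer to an electron-rich, ortho-alkoxy aryl ketone that also enolises. The fallback replaces oxidation and asymmetric reduction by a kinetic resolution and sets out from racemic 17. Lipase-catalysed acylation (Burkholderia cepacia lipase, vinyl acetate, MTBE, 35 °C) should, by the usual preference for the enantiomer with the large aryl and medium CH2 groups placed as in (R)-1-phenylethanol, acetylate the (R)-alcohol to (1R)-3-[methoxy(methyl)amino]-1-[7-(methoxymethoxy)-2,2-dimethyl-2H-chromen-6-yl]-3-oxopropyl acetate F8. The unreacted (S)-alcohol is separated by chromatography, and the route is rejoined at 19.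

**Further compounds**
F1 | step 12 | (E)-3-[7-(methoxymethoxy)-2,2-dimethyl-2H-chromen-6-yl]prop-2-enoic acid | COCOc1cc2OC(C)(C)C=Cc2cc1/C=C/C(=O)O
F2 | step 12 | (E)-1-[2-hydroxy-4,6-bis(methoxymethoxy)-3-(3-methylbut-2-en-1-yl)phenyl]-3-[7-(methoxymethoxy)-2,2-dimethyl-2H-chromen-6-yl]prop-2-en-1-one | CC(C)=CCc1c(O)c(C(=O)/C=C/c2cc3C=CC(C)(C)Oc3cc2OCOC)c(OCOC)cc1OCOC
F3 | step 12 | racemic 5,7-bis(methoxymethoxy)-2-[7-(methoxymethoxy)-2,2-dimethyl-2H-chromen-6-yl]-8-(3-methylbut-2-en-1-yl)chroman-4-one | CC(C)=CCc1c(OCOC)cc(OCOC)c2c1OC(c1cc3C=CC(C)(C)Oc3cc1OCOC)CC2=O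
F4 | step 12 | (2R,4R)-5,7-bis(methoxymethoxy)-2-[7-(methoxymethoxy)-2,2-dimethyl-2H-chromen-6-yl]-8-(3-methylbut-2-en-1-yl)chroman-4-ol | CC(C)=CCc1c(OCOC)cc(OCOC)c2c1O[C@@H](c1cc3C=CC(C)(C)Oc3cc1OCOC)C[C@H]2O
F5 | step 3 | 3,5-bis(methoxymethoxy)-2-(trimethylsilyl)phenyl N-isopropylcarbamate | C[Si](C)(C)c1c(OCOC)cc(OCOC)cc1OC(=O)NC(C)C
F6 | step 3 | 3,5-bis(methoxymethoxy)-2-(trimethylsilyl)phenol | Oc1cc(OCOC)cc(OCOC)c1[Si](C)(C)C
F7 | step 3 | [2,4-bis(methoxymethoxy)-6-(2-methylbut-3-en-2-yloxy)phenyl]trimethylsilane | C=CC(C)(C)Oc1cc(OCOC)cc(OCOC)c1[Si](C)(C)C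
F8 | step 10 | (1R)-3-[methoxy(methyl)amino]-1-[7-(methoxymethoxy)-2,2-dimethyl-2H-chromen-6-yl]-3-oxopropyl acetate | COCOc1cc2OC(C)(C)C=Cc2cc1[C@H](OC(C)=O)CC(=O)N(C)OC
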